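The whole plan depends on cutting the C6–C11 bond of ring B and handing C11 back to C1. This retro-1,2-shift, together with re-closure of a C6–C8 bond, converts the spiro[5.5]undecane into the tricyclic frame of (−)-thujopsene (a cyclopropane on a cis-decalin), so no carbon has to be added. The feature exploited is the spiro carbon C6, wedged between C5 (CMe2) and the methyl-bearing alkene carbon C1. Forward, one acid-triggered cascade opens the cyclopropane, moves C11 to C6, closes ring B and sets C6, giving (6R)-α-chamigrene. The precursor is the commercial hydrocarbon itself. C10 is then oxygenated, fixed by reagent control and chlorinated with inversion. Ring A oxidation, HBr addition, C4 bromination and carbonyl reduction finish.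

Key step: step 1

Remark (numbering): ring A = C1(CH3)=C2–C3–C4–C5(CH3)2–C6 and ring B = C6–C7–C8–C9(CH3)–C10–C11. The same labels are used in 1, where C9=C10 is the alkene, C11 the allylic CH2, C1 the carbon with the angular methyl, and C6, C7, C8 the cyclopropane. Locants in all names follow this numbering.

Remark (assumption): commercial thujopsene from cedarwood or hiba oil is taken to be the natural (−)-(1aS,4aS,8aS) enantiomer and is redistilled before use.

Step 1
Reactants: 1 (−)-thujopsene
Product: 2 (6R)-α-chamigrene [(6R)-1,5,5,9-tetramethylspiro[5.5]undeca-1,8-diene]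
Conditions: HClO4 (70 %, 2 mol %), glacial AcOH, 20 °C, GC control; quench into cold aq NaHCO3; AgNO3–SiO2 chromatography
Reagents that add atoms: none
Why: Protonation of C9=C10 at C10 gives the tertiary cyclopropylcarbinyl cation at C9, strain release breaks C6–C8 to leave the C8=C9 alkene and a tertiary C6 cation inside a seven-membered ring, C11 then shifts from C1 to C6, and the tertiary C1 cation loses a C2 proton. The closest known reaction type is the acid-catalysed cyclopropylcarbinyl–homoallyl opening with Wagner–Meerwein ring contraction, which is documented for thujopsene itself. Ring B (C6–C7–C8–C9–C10–C11) is closed by the 1,2-alkyl shift that makes C6–C11, a seven-to-six contraction and not a union of two chain termini. C6 is controlled by the C1 stereocentre of 1: ring A keeps C2 close to the nodal plane of the C6 cation, so C11 overlaps only with the lobe on the face that C8 has just left, and the shift is suprafacial. The step needs C11 migration to prevail over angular-methyl migration, solvent capture and exocyclic proton loss; a dry, weakly nucleophilic medium lets the tertiary cations interconvert before proton loss, and olefin that took the methyl-shift path re-enters the same cation manifold when resubmitted. Contact time is kept short because C6 is stereogenic only through the position of the ring B alkene, so re-protonation at C8 would erode it.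

Step 2
Reactants: 2 (6R)-α-chamigrene
Product: 4 (6S)-1,5,5,9-tetramethylspiro[5.5]undeca-1,8-dien-10-one, via 10-hydroxy-α-chamigrene 3 (not isolated)
Conditions: SeO2 (0.3 equiv), t-BuOOH (2 equiv, decane), CH2Cl2, 0 °C → rt, stopped before full conversion; aqueous work-up; crude, DMP, NaHCO3, CH2Cl2, 0 °C → rt
Reagents that add atoms: selenium dioxide, O=[Se]=O; tert-butyl hydroperoxide, CC(C)(C)OO
Why: The catalytic SeO2/t-BuOOH variant of the Riley allylic oxidation (ene reaction, then [2,3]-shift) oxygenates the ring CH2 on the more substituted alkene terminus, which is C10, returns the alkene to C8=C9 so that the C6 information is kept, and should prefer the open ring B alkene over C1=C2, which is shielded by quaternary C6; Dess–Martin oxidation then funnels both carbinol epimers into one enone, so no stereocentre is set here.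

Step 3
Reactants: 4 (6S)-1,5,5,9-tetramethylspiro[5.5]undeca-1,8-dien-10-one
Product: 5 (6S,10R)-1,5,5,9-tetramethylspiro[5.5]undeca-1,8-dien-10-ol (hydroxyl on the ring B face that carries C5)
Conditions: (S)-Me-CBS (20 mol %), catecholborane (1.8 equiv), toluene, −78 °C; MeOH, then aq NaOH wash
Reagents that add atoms: none
Why: In this Corey–Bakshi–Shibata reduction of an α-methyl cyclohexenone the C9 alkenyl arm acts as the large group, so the (S)-catalyst should deliver hydride to the face that gives the (10R)-carbinol under reagent control, catecholborane at −78 °C leaves both alkenes alone, and any material of the opposite C6 series becomes a diastereomer that chromatography can remove.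

Step 4
Reactants: 5 (6S,10R)-1,5,5,9-tetramethylspiro[5.5]undeca-1,8-dien-10-ol
Product: 6 (6S,10S)-10-chloro-1,5,5,9-tetramethylspiro[5.5]undeca-1,8-diene (chlorine on the ring B face that carries C1)
Conditions: PPh3 (1.3 equiv), Cl3CC(O)CCl3, CH2Cl2, −20 → 0 °C; used promptly
Reagents that add atoms: hexachloroacetone, ClC(Cl)(Cl)C(=O)C(Cl)(Cl)Cl
Why: In this Appel-type chlorination chloride displaces the alkoxyphosphonium group by SN2 under neutral, non-ionising conditions that are known to convert secondary allylic alcohols with inversion and little allylic transposition, which turns (10R)-OH into (10S)-Cl and avoids the C8–C9–C10 allyl cation that would scramble both C10 and C6.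

Step 5
Reactants: 6 (6S,10S)-10-chloro-1,5,5,9-tetramethylspiro[5.5]undeca-1,8-diene
Product: 7 (6S,10S)-10-chloro-1,5,5,9-tetramethylspiro[5.5]undeca-1,8-dien-3-one
Conditions: Rh2(cap)4 (1 mol %), t-BuOOH (5 equiv, decane), K2CO3 (0.5 equiv), CH2Cl2, rt
Reagents that add atoms: tert-butyl hydroperoxide, CC(C)(C)OO
Why: The dirhodium caprolactamate/t-BuOOH allylic C–H oxidation abstracts hydrogen from the unhindered C3 methylene next to the electron-rich C1=C2 alkene and oxidises the less hindered end of the C1–C2–C3 allyl radical to the β-methyl enone, whereas the ring B alkene is deactivated by the allylic chlorine and its other allylic CH2 (C7) is neopentyl; no stereocentre is made or touched.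

Step 6
Reactants: 7 (6S,10S)-10-chloro-1,5,5,9-tetramethylspiro[5.5]undeca-1,8-dien-3-one
Product: 8 (6S,9S,10S)-9-bromo-10-chloro-1,5,5,9-tetramethylspiro[5.5]undec-1-en-3-one (Br and Cl trans)
Conditions: HBr (anhydrous, excess), BHT (cat.), CH2Cl2, dark, −60 → −20 °C
Reagents that add atoms: hydrogen bromide, Br
Why: In this ionic Markovnikov hydrobromination, of the kind known for methallyl-type chlorides, the proton goes to C8 and the charge to tertiary C9, and bromide is expected to enter anti to the C10 chlorine, which A(1,2) strain with the C9 methyl holds pseudo-axial so that its lone pairs and dipole screen the syn face, giving the trans (9S,10S) array under kinetic control, while the ring A enone resists addition and BHT and darkness suppress the radical chain.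

Step 7
Reactants: 8 (6S,9S,10S)-9-bromo-10-chloro-1,5,5,9-tetramethylspiro[5.5]undec-1-en-3-one
Product: 10 (4R,6R,9S,10S)-4,9-dibromo-10-chloro-1,5,5,9-tetramethylspiro[5.5]undec-1-en-3-one, via C3 trimethylsilyl dienol ether 9 (not isolated)
Conditions: LiHMDS (1.1 equiv), TMSCl (1.3 equiv), THF, −78 °C; then NBS (1.05 equiv), −78 → −40 °C
Reagents that add atoms: N-bromosuccinimide, O=C1CCC(=O)N1Br; chlorotrimethylsilane, C[Si](C)(C)Cl (silicon only in 9)
Why: Kinetic α′-enolisation of an isophorone-type enone at C4 followed by silyl enol ether bromination should let NBS attack C4 along the axial trajectory anti to the pseudo-axial C5 methyl, in the half-chair that turns the C1 methyl away from the chlorinated C10–C11 flank, that is on the ring A face that carries C11, after which the bromide relaxes to the equatorial position of (4R)-10; one equivalent of hindered amide at −78 °C spares the tertiary bromide.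

Step 8
Reactants: 10 (4R,6R,9S,10S)-4,9-dibromo-10-chloro-1,5,5,9-tetramethylspiro[5.5]undec-1-en-3-one
Product: 11 (3S,4R,6R,9S,10S)-4,9-dibromo-10-chloro-1,5,5,9-tetramethylspiro[5.5]undec-1-en-3-ol (target)
Conditions: DIBAL-H (1.3 equiv), CH2Cl2, −78 °C; aq Rochelle salt
Reagents that add atoms: none
Why: In this DIBAL-H 1,2-reduction of the α′-bromo enone the axial C5 methyl blocks the axial approach to C3, so hydride should arrive from the opposite side and leave the C3 hydroxyl pseudo-axial and cis to the equatorial C4 bromine, which is (3S), a cis-bromohydrin that cannot close to an epoxide, and the alkyl halides are inert at −78 °C.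

Compound list
1 | (−)-thujopsene, (1aS,4aS,8aS)-2,4a,8,8-tetramethyl-1,1a,4,4a,5,6,7,8-octahydrocyclopropa[d]naphthalene | CC1=CC[C@]2(C)CCCC(C)(C)[C@@]23C[C@@H]13 | starting material
2 | (6R)-α-chamigrene | CC1=CCCC(C)(C)[C@@]12CC=C(C)CC2 | intermediate
3 | 10-hydroxy-α-chamigrene, both C10 epimers | CC1=CCCC(C)(C)[C@@]12CC=C(C)C(O)C2 | intermediate
4 | (6S)-1,5,5,9-tetramethylspiro[5.5]undeca-1,8-dien-10-one | CC1=CCCC(C)(C)[C@@]12CC=C(C)C(=O)C2 | intermediate
5 | (6S,10R)-1,5,5,9-tetramethylspiro[5.5]undeca-1,8-dien-10-ol | CC1=CCCC(C)(C)[C@@]12CC=C(C)[C@H](O)C2 | intermediate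
6 | (6S,10S)-10-chloro-1,5,5,9-tetramethylspiro[5.5]undeca-1,8-diene | CC1=CCCC(C)(C)[C@@]12CC=C(C)[C@@H](Cl)C2 | intermediate
7 | (6S,10S)-10-chloro-1,5,5,9-tetramethylspiro[5.5]undeca-1,8-dien-3-one | CC1=CC(=O)CC(C)(C)[C@@]12CC=C(C)[C@@H](Cl)C2 | intermediate
8 | (6S,9S,10S)-9-bromo-10-chloro-1,5,5,9-tetramethylspiro[5.5]undec-1-en-3-one | CC1=CC(=O)CC(C)(C)[C@@]12CC[C@](C)(Br)[C@@H](Cl)C2 | intermediate
9 | (6R,9S,10S)-9-bromo-10-chloro-1,5,5,9-tetramethyl-3-(trimethylsilyloxy)spiro[5.5]undeca-1,3-diene | CC1=CC(O[Si](C)(C)C)=CC(C)(C)[C@@]12CC[C@](C)(Br)[C@@H](Cl)C2 | intermediate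
10 | (4R,6R,9S,10S)-4,9-dibromo-10-chloro-1,5,5,9-tetramethylspiro[5.5]undec-1-en-3-one | CC1=CC(=O)[C@H](Br)C(C)(C)[C@@]12CC[C@](C)(Br)[C@@H](Cl)C2 | intermediate
11 | (3S,4R,6R,9S,10S)-4,9-dibromo-10-chloro-1,5,5,9-tetramethylspiro[5.5]undec-1-en-3-ol | CC1=C[C@H](O)[C@H](Br)C(C)(C)[C@@]12CC[C@](C)(Br)[C@@H](Cl)C2 | target

Total step count: 8. Longest linear sequence: 8 steps (1 → 11).

Steps most likely to fail

Step 1. The angular methyl may migrate faster than C11, the dienes may isomerise further under the acid, and re-protonation of ring B may wash out the C6 configuration. The fallback sets out from 1 and comes back at 4. Compound 1 is epoxidised at C9=C10 (mCPBA, NaHCO3, CH2Cl2, 0 °C) to thujopsene 9,10-epoxide F1, drawn with oxygen anti to the cyclopropane methylene; the face is immaterial because C10 is later taken to the ketone. The C9–O bond is then ionised with BF3·OEt2 in CH2Cl2 at −78 °C, a trigger known from the cyclopropane-opening chemistry of 2-carene oxide. The same C6–C8 cleavage and C1→C6 shift of C11 then run without a free proton source. C10 arrives already oxygenated as carbinol 3, and ring B can no longer lose its bias by alkene migration. DMP oxidation as in step 2 rejoins the route at 4, so the selenium oxidation is no longer needed.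

Step 6. Facial control at C9 may be lost if bromide attacks while the chlorine lies pseudo-equatorial. The tertiary bromide may equilibrate under the acid, and the allylic chloride may ionise or exchange halide before addition. The fallback sets out from 7 and comes back at 8, and no new compound is made (F0). The alkene is hydrobrominated by metal-hydride hydrogen atom transfer (Co(acac)2, t-BuOOH, Et3SiH, tosyl bromide as bromine-atom donor, n-PrOH, rt). Hydrogen is delivered to C8, and the tertiary C9 radical takes bromine from the bulky sulfonyl bromide. No acid is present, so the allylic chloride cannot ionise. The stereo-determining event changes from ion-pair collapse to radical capture. Such catalysts select electron-neutral alkenes over hindered β,β-disubstituted enones.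

Step 7. Facial selectivity at C4 may be poor, because the two faces of the dienol ether differ only through the remote substitution of ring B, and the bromide may epimerise on work-up. The fallback sets out from 8 and comes back at 10. If NBS prefers the other face, the same bromination gives the (4S)-bromo enone F2. This is deprotonated (LiHMDS, THF, −78 °C) to its lithium bromodienolate F3 and quenched kinetically with AcOH at −78 °C. C4 is then set by C–H bond formation instead of C–Br bond formation. A proton that arrives on the face preferred by electrophiles pushes bromine to the opposite face, which is the (4R) configuration of 10. C5 is quaternary, so the bromoenolate has no elimination pathway.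

Further compounds
F1 | step 1 | thujopsene 9,10-epoxide (oxygen anti to C7) | C[C@@]12O[C@@H]1C[C@]3(C)CCCC(C)(C)[C@@]34C[C@@H]24
F0 | step 6 | none | none
F2 | step 7 | (4S,6R,9S,10S)-4,9-dibromo-10-chloro-1,5,5,9-tetramethylspiro[5.5]undec-1-en-3-one | CC1=CC(=O)[C@@H](Br)C(C)(C)[C@@]12CC[C@](C)(Br)[C@@H](Cl)C2
F3 | step 7 | lithium C3,C4-bromodienolate of F2 | CC1=CC([O-])=C(Br)C(C)(C)[C@@]12CC[C@](C)(Br)[C@@H](Cl)C2.[Li+]
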